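## Retrosynthetic overview

1. Feature: the central benzene ring is hexasubstituted, with benzoyloxy oxygens on C1 and C2, 4-hydroxyphenyl rings on C3 and C6, and hydroxyl oxygens on C4 and C5. The oxygens on C2 and C5 are para and the C1 oxygen flanks C2, which is the pattern left when a 4-(2-alkoxyalkenyl)-4-oxycyclobutenone is ring-expanded to a phenol.
2. Key disconnection: the C1–C2 bond is cut, leading back through a dienylketene to a cyclobutenone. C2 is the old carbonyl carbon, C3/C4 the old ring alkene, C5 the old carbinol carbon, and C6/C1 the alkenyl carbons.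
3. The cyclobutenone is cut at C5–C6 into a 3-aryl-4-benzyloxycyclobutenedione (from squaric acid and an aryl bromide) and an oxygen-chelated 1-aryl-2-alkoxyvinyllithium (from an arylacetylene).
4. Ring order: both outer rings are bought. The four-membered squarate ring is carried to the key step, where it becomes the central six-membered ring, the only ring formed.
5. The central oxygens emerge as OH (C2), OPMB (C1), OBn (C4) and OTBS (C5). The endgame is therefore benzoylation, PMB removal, benzoylation, TBS removal and hydrogenolysis, with no selective acylation.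

Key step: step 8

Abbreviations: Bn benzyl, Bz benzoyl, PMB 4-methoxybenzyl, TBS tert-butyldimethylsilyl.

Remark on the chemistry (alkene geometry): the enol ether oxygen is placed cis to the four-membered ring carbon (Z alkene). Only the vinyllithium with lithium cis to oxygen is chelated and has no anti-periplanar path for loss of lithium alkoxide. The geometry is erased in the key step, so either isomer would give the same arene.

Remark on the chemistry (C1 protecting group): the C1 oxygen is carried as a PMB ether.
- A primary alkoxide adds dependably to the arylacetylene, whereas a tert-butyl enol ether has no comparably short and reliable access.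
- The slim OCH2 link is the smaller group to point toward the ketene.
- Mild acid removes it beside benzyl and aryl silyl ethers.

Remark on the chemistry (stereochemistry): all cyclobutenone carbinols are racemic and the target is achiral.

## Route

Step 1
Reactants: 1 squaric acid
Product: 2 3,4-bis(benzyloxy)cyclobut-3-ene-1,2-dione (dibenzyl squarate)
Conditions: BnOH (excess), PhMe, reflux, Dean–Stark trap
Reagents that add atoms: benzyl alcohol, OCc1ccccc1
Why: Squaric acid is a strong vinylogous acid that catalyses its own Fischer-type esterification, and azeotropic removal of water should carry both acidic hydroxyl groups through to the benzyl vinylogous esters.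

Step 2
Reactants: 3 1-(benzyloxy)-4-bromobenzene; 2 dibenzyl squarate
Product: 5 racemic 2,3-bis(benzyloxy)-4-[4-(benzyloxy)phenyl]-4-hydroxycyclobut-2-en-1-one, via 4-(benzyloxy)phenyllithium 4 (not isolated)
Conditions: n-BuLi, THF, −78 °C; then 2, THF, −78 °C; aq. NH4Cl
Reagents that add atoms: none
Why: Bromine–lithium exchange followed by 1,2-addition of the aryllithium to one of the two equivalent squarate carbonyl groups is the standard entry to 4-aryl-4-hydroxycyclobutenones, the anionic adduct resists a second addition at low temperature, and the new carbinol centre forms as a racemate that is flattened again in step 3.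

Step 3
Reactants: 5 racemic 2,3-bis(benzyloxy)-4-[4-(benzyloxy)phenyl]-4-hydroxycyclobut-2-en-1-one
Product: 6 3-(benzyloxy)-4-[4-(benzyloxy)phenyl]cyclobut-3-ene-1,2-dione
Conditions: conc. aq. HCl (cat.), CH2Cl2, rt
Reagents that add atoms: none
Why: Acid ionises the tertiary carbinol to a cyclobutenyl cation stabilised by the 4-alkoxyphenyl group and the ring oxygens, water returns at the distal benzyloxy-bearing carbon and benzyl alcohol is expelled, which is the established acid-catalysed 1,3-carbonyl transposition of squarate adducts to 3-alkoxy-4-arylcyclobutenediones.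

Step 4
Reactants: 7 1-(benzyloxy)-4-ethynylbenzene
Product: 8 1-(benzyloxy)-4-{(Z)-2-[(4-methoxybenzyl)oxy]ethenyl}benzene
Conditions: 4-MeOC6H4CH2OH, CsOH·H2O (20 mol %), NMP, 100 °C, N2
Reagents that add atoms: 4-methoxybenzyl alcohol, COc1ccc(CO)cc1
Why: Base-catalysed anti-Markovnikov hydroalkoxylation of an arylacetylene, in which the unhindered primary alkoxide attacks the terminal carbon and the benzylic vinyl anion is protonated anti to it, should give mainly the Z enol ether, and the aryl benzyl ether is inert to the base.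

Step 5
Reactants: 8 1-(benzyloxy)-4-{(Z)-2-[(4-methoxybenzyl)oxy]ethenyl}benzene
Product: 10 1-(benzyloxy)-4-{(Z)-1-bromo-2-[(4-methoxybenzyl)oxy]ethenyl}benzene (Br cis to O), via dibromo ether 9 (not isolated)
Conditions: Br2, CH2Cl2, −78 °C; then Et3N, −78 °C → rt
Reagents that add atoms: bromine, BrBr
Why: Bromination–dehydrobromination of an enol ether: bromine adds to the very electron-rich alkene much faster than it substitutes the alkoxyarene rings at −78 °C, and the amine then removes the acidic benzylic hydrogen from the easily ionised α-bromo ether with the aryl group turned away from the alkoxy group, so that bromine ends up cis to oxygen.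

Step 6
Reactants: 10 1-(benzyloxy)-4-{(Z)-1-bromo-2-[(4-methoxybenzyl)oxy]ethenyl}benzene; 6 3-(benzyloxy)-4-[4-(benzyloxy)phenyl]cyclobut-3-ene-1,2-dione
Product: 12 racemic 3-(benzyloxy)-2-[4-(benzyloxy)phenyl]-4-{(Z)-1-[4-(benzyloxy)phenyl]-2-[(4-methoxybenzyl)oxy]ethenyl}-4-hydroxycyclobut-2-en-1-one, via chelated vinyllithium 11 (not isolated)
Conditions: t-BuLi (2 equiv), Et2O, −78 °C; then 6, THF, −78 °C; aq. NH4Cl
Reagents that add atoms: none
Why: Bromine–lithium exchange with retention gives the vinyllithium in which lithium is cis to and chelated by the ether oxygen, an arrangement that has no anti-periplanar path for loss of lithium alkoxide, and this nucleophile should add 1,2 to the ketone-like carbonyl of 6 next to the benzyloxy-bearing carbon rather than to the deactivated vinylogous ester carbonyl, as alkenyllithiums do with 3-alkoxy-4-arylcyclobutenediones, the carbinol centre forming as a racemate that vanishes in step 8.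

Step 7
Reactants: 12 the racemic alkenyl carbinol
Product: 13 racemic 3-(benzyloxy)-2-[4-(benzyloxy)phenyl]-4-{(Z)-1-[4-(benzyloxy)phenyl]-2-[(4-methoxybenzyl)oxy]ethenyl}-4-[(tert-butyldimethylsilyl)oxy]cyclobut-2-en-1-one
Conditions: TBSOTf, 2,6-lutidine, CH2Cl2, −78 → 0 °C
Reagents that add atoms: tert-butyldimethylsilyl triflate, CC(C)(C)[Si](C)(C)OS(=O)(=O)C(F)(F)F
Why: Silyl triflate and a hindered pyridine base silylate tertiary alcohols, the tied-back bonds of the four-membered ring leave this hydroxyl group unusually open, and the buffered cold medium should spare the enol ether and prevent ionisation of the doubly allylic carbinol.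

Step 8
Reactants: 13 the racemic 4-alkenyl-4-silyloxycyclobutenone
Product: 16 3'-(benzyloxy)-4,4''-bis(benzyloxy)-2'-[(tert-butyldimethylsilyl)oxy]-6'-[(4-methoxybenzyl)oxy]-1,1':4',1''-terphenyl-5'-ol, via dienylketene 14 (not isolated), via cyclohexadienone 15 (not isolated)
Conditions: PhMe (degassed, dilute), 110 °C, Ar
Reagents that add atoms: none
Why: Heating opens the bond between the carbonyl carbon and the silyloxy carbon of the cyclobutenone in a conrotatory four-electron process, and the strong preference of the donor silyloxy group to rotate outward swings the alkenyl group inward, so that 14 forms with the enol ether next to the ketene. A disrotatory six-electron electrocyclisation then bonds the sp ketene carbon (C2) to the enol ether CH (C1) and closes the central six-membered ring as dienone 15, whose C1–H enolises to phenol 16; this is the Moore rearrangement, well established for 4-alkenyl-4-hydroxy- and 4-silyloxycyclobutenones. The one sp3 centre of 15 and the alkene geometry are both erased on aromatisation, so no stereocentre has to be controlled. The selectivities needed are torquoselectivity, secured by OTBS standing against a carbon substituent on the breaking bond, and closure in spite of the inward-pointing alkoxy group, which is helped by the empty in-plane side of the ketene carbon, by the slim OCH2 link of the ether and by the fact that dienylketenes with fully substituted termini are known to cyclise. Ring opening is reversible whereas aromatisation is not, so a slow closure should cost time rather than material, and the substitution pattern was already fixed by the regioselective addition of step 6. The product carries four different oxygen functions (OH on C2, OPMB on C1, OBn on C4, OTBS on C5), which is what the endgame requires.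

Step 9
Reactants: 16 the terphenylol
Product: 17 3'-(benzyloxy)-4,4''-bis(benzyloxy)-2'-[(tert-butyldimethylsilyl)oxy]-6'-[(4-methoxybenzyl)oxy]-1,1':4',1''-terphenyl-5'-yl benzoate
Conditions: BzCl, Et3N, DMAP (cat.), CH2Cl2, 0 °C → rt
Reagents that add atoms: benzoyl chloride, O=C(Cl)c1ccccc1
Why: DMAP-catalysed acylation of the only free hydroxyl group, the C2 phenol, which is flanked by an aryl and an alkoxy group but should still react by way of the N-benzoylpyridinium salt.

Step 10
Reactants: 17 the monobenzoate
Product: 18 3'-(benzyloxy)-4,4''-bis(benzyloxy)-2'-[(tert-butyldimethylsilyl)oxy]-6'-hydroxy-1,1':4',1''-terphenyl-5'-yl benzoate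
Conditions: TFA, Et3SiH, CH2Cl2, 0 °C
Reagents that add atoms: none
Why: Acidolysis of an aryl 4-methoxybenzyl ether proceeds through the stabilised 4-methoxybenzyl cation under conditions that plain benzyl ethers, the hindered aryl silyl ether and the benzoate tolerate, triethylsilane reduces the cation before it can alkylate the outer rings, and a benzoyl shift between the C1 and C2 oxygens would be harmless because both are benzoylated in the end.

Step 11
Reactants: 18 the hydroxy benzoate
Product: 19 3'-(benzyloxy)-4,4''-bis(benzyloxy)-2'-[(tert-butyldimethylsilyl)oxy]-1,1':4',1''-terphenyl-5',6'-diyl dibenzoate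
Conditions: BzCl, Et3N, DMAP (cat.), CH2Cl2, 0 °C → rt
Reagents that add atoms: benzoyl chloride, O=C(Cl)c1ccccc1
Why: The same DMAP-catalysed acylation, now of the C1 phenol (or of its C2 isomer after an acyl shift), converges on the single C1/C2 dibenzoate.

Step 12
Reactants: 19 the silylated dibenzoate
Product: 20 3'-(benzyloxy)-4,4''-bis(benzyloxy)-2'-hydroxy-1,1':4',1''-terphenyl-5',6'-diyl dibenzoate
Conditions: HF·pyridine, pyridine, THF, 0 °C → rt
Reagents that add atoms: none
Why: Fluoride-driven cleavage of the aryl silyl ether through formation of the strong Si–F bond is run in an acidic buffered medium so that no phenoxide arises that could attack the aryl benzoates, and the freed C5 hydroxyl has no ester on a neighbouring carbon that could migrate to it.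

Step 13
Reactants: 20 the tribenzyl ether
Product: 21 2',3',4,4''-tetrahydroxy-1,1':4',1''-terphenyl-5',6'-diyl dibenzoate (CNP0216579.0)
Conditions: H2 (1 atm), 10% Pd/C, EtOAc–THF, rt; filtration under Ar
Reagents that add atoms: none
Why: Heterogeneous catalytic hydrogenolysis cleaves the three benzylic C–O bonds under one atmosphere of hydrogen while the aryl benzoates and the arene rings are untouched, and the neutral non-oxidising medium suits the air-sensitive catechol unit at C4/C5.

## Compound list

1 | squaric acid | O=C1C(O)=C(O)C1=O | starting material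
2 | 3,4-bis(benzyloxy)cyclobut-3-ene-1,2-dione | O=C1C(OCc2ccccc2)=C(OCc2ccccc2)C1=O | intermediate
3 | 1-(benzyloxy)-4-bromobenzene | Brc1ccc(OCc2ccccc2)cc1 | starting material
4 | 4-(benzyloxy)phenyllithium | [Li]c1ccc(OCc2ccccc2)cc1 | intermediate
5 | racemic 2,3-bis(benzyloxy)-4-[4-(benzyloxy)phenyl]-4-hydroxycyclobut-2-en-1-one | O=C1C(OCc2ccccc2)=C(OCc2ccccc2)C1(O)c1ccc(OCc2ccccc2)cc1 | intermediate
6 | 3-(benzyloxy)-4-[4-(benzyloxy)phenyl]cyclobut-3-ene-1,2-dione | O=C1C(=O)C(OCc2ccccc2)=C1c1ccc(OCc2ccccc2)cc1 | intermediate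
7 | 1-(benzyloxy)-4-ethynylbenzene | C#Cc1ccc(OCc2ccccc2)cc1 | starting material
8 | 1-(benzyloxy)-4-{(Z)-2-[(4-methoxybenzyl)oxy]ethenyl}benzene | COc1ccc(CO/C=C\c2ccc(OCc3ccccc3)cc2)cc1 | intermediate
9 | 1-(benzyloxy)-4-{1,2-dibromo-2-[(4-methoxybenzyl)oxy]ethyl}benzene (diastereomer mixture) | COc1ccc(COC(Br)C(Br)c2ccc(OCc3ccccc3)cc2)cc1 | intermediate
10 | 1-(benzyloxy)-4-{(Z)-1-bromo-2-[(4-methoxybenzyl)oxy]ethenyl}benzene | COc1ccc(CO/C=C(\Br)c2ccc(OCc3ccccc3)cc2)cc1 | intermediate
11 | 1-[4-(benzyloxy)phenyl]-2-[(4-methoxybenzyl)oxy]ethenyllithium, Li cis to O | COc1ccc(CO/C=C(\[Li])c2ccc(OCc3ccccc3)cc2)cc1 | intermediate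
12 | racemic 3-(benzyloxy)-2-[4-(benzyloxy)phenyl]-4-{(Z)-1-[4-(benzyloxy)phenyl]-2-[(4-methoxybenzyl)oxy]ethenyl}-4-hydroxycyclobut-2-en-1-one | O=C1C(c2ccc(OCc3ccccc3)cc2)=C(OCc2ccccc2)C1(O)/C(=C\OCc1ccc(OC)cc1)c1ccc(OCc2ccccc2)cc1 | intermediate
13 | racemic 3-(benzyloxy)-2-[4-(benzyloxy)phenyl]-4-{(Z)-1-[4-(benzyloxy)phenyl]-2-[(4-methoxybenzyl)oxy]ethenyl}-4-[(tert-butyldimethylsilyl)oxy]cyclobut-2-en-1-one | O=C1C(c2ccc(OCc3ccccc3)cc2)=C(OCc2ccccc2)C1(O[Si](C)(C)C(C)(C)C)/C(=C\OCc1ccc(OC)cc1)c1ccc(OCc2ccccc2)cc1 | intermediate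
14 | dienylketene: 3-(benzyloxy)-2,5-bis[4-(benzyloxy)phenyl]-4-[(tert-butyldimethylsilyl)oxy]-6-[(4-methoxybenzyl)oxy]hexa-1,3,5-trien-1-one, alkenyl group cis to the ketenyl carbon | O=C=C(c1ccc(OCc2ccccc2)cc1)/C(OCc1ccccc1)=C(O[Si](C)(C)C(C)(C)C)\C(c1ccc(OCc2ccccc2)cc1)=C/OCc1ccc(OC)cc1 | intermediate
15 | racemic 3-(benzyloxy)-2,5-bis[4-(benzyloxy)phenyl]-4-[(tert-butyldimethylsilyl)oxy]-6-[(4-methoxybenzyl)oxy]cyclohexa-2,4-dien-1-one | O=C1C(c2ccc(OCc3ccccc3)cc2)=C(OCc2ccccc2)C(O[Si](C)(C)C(C)(C)C)=C(c2ccc(OCc3ccccc3)cc2)C1OCc1ccc(OC)cc1 | intermediate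
16 | 3'-(benzyloxy)-4,4''-bis(benzyloxy)-2'-[(tert-butyldimethylsilyl)oxy]-6'-[(4-methoxybenzyl)oxy]-1,1':4',1''-terphenyl-5'-ol | Oc1c(-c2ccc(OCc3ccccc3)cc2)c(OCc2ccccc2)c(O[Si](C)(C)C(C)(C)C)c(-c2ccc(OCc3ccccc3)cc2)c1OCc1ccc(OC)cc1 | intermediate
17 | 3'-(benzyloxy)-4,4''-bis(benzyloxy)-2'-[(tert-butyldimethylsilyl)oxy]-6'-[(4-methoxybenzyl)oxy]-1,1':4',1''-terphenyl-5'-yl benzoate | O=C(Oc1c(-c2ccc(OCc3ccccc3)cc2)c(OCc2ccccc2)c(O[Si](C)(C)C(C)(C)C)c(-c2ccc(OCc3ccccc3)cc2)c1OCc1ccc(OC)cc1)c1ccccc1 | intermediate
18 | 3'-(benzyloxy)-4,4''-bis(benzyloxy)-2'-[(tert-butyldimethylsilyl)oxy]-6'-hydroxy-1,1':4',1''-terphenyl-5'-yl benzoate | O=C(Oc1c(-c2ccc(OCc3ccccc3)cc2)c(OCc2ccccc2)c(O[Si](C)(C)C(C)(C)C)c(-c2ccc(OCc3ccccc3)cc2)c1O)c1ccccc1 | intermediate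
19 | 3'-(benzyloxy)-4,4''-bis(benzyloxy)-2'-[(tert-butyldimethylsilyl)oxy]-1,1':4',1''-terphenyl-5',6'-diyl dibenzoate | O=C(Oc1c(OC(=O)c2ccccc2)c(-c2ccc(OCc3ccccc3)cc2)c(O[Si](C)(C)C(C)(C)C)c(OCc2ccccc2)c1-c1ccc(OCc2ccccc2)cc1)c1ccccc1 | intermediate
20 | 3'-(benzyloxy)-4,4''-bis(benzyloxy)-2'-hydroxy-1,1':4',1''-terphenyl-5',6'-diyl dibenzoate | O=C(Oc1c(OC(=O)c2ccccc2)c(-c2ccc(OCc3ccccc3)cc2)c(O)c(OCc2ccccc2)c1-c1ccc(OCc2ccccc2)cc1)c1ccccc1 | intermediate
21 | 2',3',4,4''-tetrahydroxy-1,1':4',1''-terphenyl-5',6'-diyl dibenzoate (CNP0216579.0) | O=C(Oc1c(OC(=O)c2ccccc2)c(-c2ccc(O)cc2)c(O)c(O)c1-c1ccc(O)cc1)c1ccccc1 | target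

## Step count and risks

Total step count: 13.
Longest linear sequence: 11 (steps 1–3, then 6–13). The alkyne branch (steps 4 and 5) joins at step 6.

**Step 8.** The alkoxy group points into the forming ring and may retard the six-electron closure. The ketene could then revert repeatedly and be drained by dimerisation or by capture with traces of water, and long heating could cost the silyl group.

The fallback sets out from 13 and comes back at 16. The alkene is inverted before heating by visible-light triplet sensitisation (fac-Ir(ppy)3, 450 nm, THF, rt). The Z isomer, whose aryl ring can lie in the alkene plane, accepts energy. The isomer with the aryl ring twisted by a cis alkoxy group does not, so it should accumulate as the (E)-configured silyl ether F1. Heating F1 in toluene then turns hydrogen rather than oxygen toward the ketene and should give 16 by the same ring expansion.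

**Step 6.** Three processes may compete with addition:
- the α-aryl vinyllithium may invert its configuration and then lose lithium 4-methoxybenzyl oxide by anti elimination;
- a proton may be transferred from the benzylic OCH2 group;
- the reagent may attack the wrong carbonyl group.

The fallback sets out from 6, with the alkenyl partner drawn from 7, and comes back at 19. It installs the C1 oxygen after the ring expansion.
- Alkyne 7 is hydrobrominated in the Markovnikov sense (HBr from TMSBr and MeOH, CH2Cl2, −40 °C) to 1-(benzyloxy)-4-(1-bromoethenyl)benzene F2.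
- t-BuLi in THF at −78 °C converts it into 1-[4-(benzyloxy)phenyl]ethenyllithium F3, which has no β-leaving group and adds to the same carbonyl of 6 to give the 4-(1-arylethenyl) carbinol F4.
- Silylation as in step 7 gives the silyl ether F5, and heating in toluene gives the C1-unsubstituted terphenylol F6.
- 2-Iodoxybenzoic acid in DMF oxygenates this phenol at its only free ring position to the ortho-quinone F7.
- Na2S2O4 reduces it to the catechol F8, and double benzoylation (BzCl, Et3N, DMAP) gives 19.

**Step 4.** Nucleophilic attack on the electron-rich alkyne may be sluggish, the base may be tied up as acetylide, and the benzylic alcohol may degrade at the temperature needed.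

The fallback sets out from 7 and comes back at 8.
- Anti-Markovnikov hydration (CpRuCl(dppm) cat., aqueous 2-propanol, 100 °C) gives [4-(benzyloxy)phenyl]acetaldehyde F9.
- Acetalisation with 4-methoxybenzyl alcohol (PPTS, PhMe, molecular sieves) gives the bis(4-methoxybenzyl) acetal F10.
- TMSOTf and i-Pr2NEt in CH2Cl2 eliminate one alkoxy group to give 8 together with its E isomer F11.
- The mixture can be taken into step 5, because reversible ionisation of the α-bromo ether should let both isomers converge on 10.

## Further compounds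

F1 | step 8 | racemic 3-(benzyloxy)-2-[4-(benzyloxy)phenyl]-4-{(E)-1-[4-(benzyloxy)phenyl]-2-[(4-methoxybenzyl)oxy]ethenyl}-4-[(tert-butyldimethylsilyl)oxy]cyclobut-2-en-1-one | O=C1C(c2ccc(OCc3ccccc3)cc2)=C(OCc2ccccc2)C1(O[Si](C)(C)C(C)(C)C)/C(=C/OCc1ccc(OC)cc1)c1ccc(OCc2ccccc2)cc1
F2 | step 6 | 1-(benzyloxy)-4-(1-bromoethenyl)benzene | C=C(Br)c1ccc(OCc2ccccc2)cc1
F3 | step 6 | 1-[4-(benzyloxy)phenyl]ethenyllithium | [Li]C(=C)c1ccc(OCc2ccccc2)cc1
F4 | step 6 | racemic 3-(benzyloxy)-2-[4-(benzyloxy)phenyl]-4-{1-[4-(benzyloxy)phenyl]ethenyl}-4-hydroxycyclobut-2-en-1-one | O=C1C(c2ccc(OCc3ccccc3)cc2)=C(OCc2ccccc2)C1(O)C(=C)c1ccc(OCc2ccccc2)cc1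
F5 | step 6 | racemic 3-(benzyloxy)-2-[4-(benzyloxy)phenyl]-4-{1-[4-(benzyloxy)phenyl]ethenyl}-4-[(tert-butyldimethylsilyl)oxy]cyclobut-2-en-1-one | O=C1C(c2ccc(OCc3ccccc3)cc2)=C(OCc2ccccc2)C1(O[Si](C)(C)C(C)(C)C)C(=C)c1ccc(OCc2ccccc2)cc1
F6 | step 6 | 3'-(benzyloxy)-4,4''-bis(benzyloxy)-2'-[(tert-butyldimethylsilyl)oxy]-1,1':4',1''-terphenyl-5'-ol | Oc1cc(-c2ccc(OCc3ccccc3)cc2)c(O[Si](C)(C)C(C)(C)C)c(OCc2ccccc2)c1-c1ccc(OCc2ccccc2)cc1
F7 | step 6 | 4-(benzyloxy)-3,6-bis[4-(benzyloxy)phenyl]-5-[(tert-butyldimethylsilyl)oxy]cyclohexa-3,5-diene-1,2-dione | O=C1C(=O)C(c2ccc(OCc3ccccc3)cc2)=C(O[Si](C)(C)C(C)(C)C)C(OCc2ccccc2)=C1c1ccc(OCc2ccccc2)cc1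
F8 | step 6 | 3'-(benzyloxy)-4,4''-bis(benzyloxy)-2'-[(tert-butyldimethylsilyl)oxy]-1,1':4',1''-terphenyl-5',6'-diol | Oc1c(O)c(-c2ccc(OCc3ccccc3)cc2)c(O[Si](C)(C)C(C)(C)C)c(OCc2ccccc2)c1-c1ccc(OCc2ccccc2)cc1
F9 | step 4 | [4-(benzyloxy)phenyl]acetaldehyde | O=CCc1ccc(OCc2ccccc2)cc1
F10 | step 4 | 1-(benzyloxy)-4-{2,2-bis[(4-methoxybenzyl)oxy]ethyl}benzene | COc1ccc(COC(Cc2ccc(OCc3ccccc3)cc2)OCc2ccc(OC)cc2)cc1
F11 | step 4 | 1-(benzyloxy)-4-{(E)-2-[(4-methoxybenzyl)oxy]ethenyl}benzene | COc1ccc(CO/C=C/c2ccc(OCc3ccccc3)cc2)cc1
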